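**Retrosynthetic overview**
- Late stage: MOM removal ⇐ Dakin oxidation (ArCHO → ArOH) ⇐ OH/CHO-directed dibromination. Ring A's catechol and its 2,6-dibromo pattern both come from a 4-substituted salicylaldehyde, so ring A needs no protecting group.
- Key disconnection: the ring A aryl–CH2(O) bond. 4-Bromo-2-hydroxybenzaldehyde (aryl electrophile) is joined to a potassium (benzyloxymethyl)trifluoroborate carrying the complete ring B, an α-alkoxymethyl carbanion (d1) equivalent, by Ni/photoredox cross-coupling.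
- Trifluoroborate ⇐ tribromo bis-MOM benzyl alcohol + BrCH2BF3K; the alcohol ⇐ exhaustive bromination, MOM protection and reduction of 3,4-dihydroxybenzaldehyde.
- Rings: no ring is formed. Both benzene rings are purchased; ring B is elaborated first and ring A is attached in the key step.

Assumptions: the target has no stereocentre (it is achiral), so no enantiocontrol is needed. Where one reagent repeats the same reaction at several positions in one operation (polybromination, double protection), the partly reacted species are not numbered.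

**Step 1**
Reactants: 1 3,4-dihydroxybenzaldehyde
Product: 2 2,3,6-tribromo-4,5-dihydroxybenzaldehyde
Conditions: Br2 (3.5 equiv), Fe powder (5 mol %), AcOH, rt → 70 °C
Reagents that add atoms: bromine, BrBr
Why: Exhaustive electrophilic aromatic bromination: each of the three free positions is ortho or para to a phenolic OH, so excess Br2 with FeBr3 catalysis fills all of them, while the formyl group prevents ipso attack and quinone-methide chemistry at C1.

**Step 2**
Reactants: 2 2,3,6-tribromo-4,5-dihydroxybenzaldehyde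
Product: 3 2,3,6-tribromo-4,5-bis(methoxymethoxy)benzaldehyde
Conditions: MOMCl (3 equiv), i-Pr2NEt (4 equiv), CH2Cl2, 0 °C → rt
Reagents that add atoms: chloromethyl methyl ether, COCCl
Why: O-alkylation (Williamson-type acetal formation) of the two acidic bromophenols with the highly reactive α-chloro ether masks the catechol against alkoxide, photoredox, NBS and peroxide conditions.

**Step 3**
Reactants: 3 2,3,6-tribromo-4,5-bis(methoxymethoxy)benzaldehyde
Product: 4 [2,3,6-tribromo-4,5-bis(methoxymethoxy)phenyl]methanol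
Conditions: NaBH4, THF/MeOH, 0 °C
Reagents that add atoms: none
Why: Chemoselective borohydride reduction of the aldehyde; aryl bromides and MOM acetals are inert.

**Step 4**
Reactants: 4 [2,3,6-tribromo-4,5-bis(methoxymethoxy)phenyl]methanol; 5 potassium (bromomethyl)trifluoroborate
Product: 7 potassium trifluoro({[2,3,6-tribromo-4,5-bis(methoxymethoxy)phenyl]methoxy}methyl)borate, via potassium [2,3,6-tribromo-4,5-bis(methoxymethoxy)phenyl]methanolate 6 (not isolated)
Conditions: KHMDS (1.3 equiv, with 1.3 equiv of 4), THF, 0 °C; then 5 (1.0 equiv), rt, 16 h; acetone extraction, Et2O precipitation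
Reagents that add atoms: none
Why: SN2 displacement of bromide from the α-bromomethyl borate by the potassium alkoxide (Molander etherification) gives a bench-stable α-alkoxymethyl carbanion equivalent; the ring has no C–H and the aryl bromides do not react with an alkoxide.

**Step 5 (key step)**
Reactants: 7 potassium trifluoro({[2,3,6-tribromo-4,5-bis(methoxymethoxy)phenyl]methoxy}methyl)borate; 8 4-bromo-2-hydroxybenzaldehyde
Product: 9 2-hydroxy-4-({[2,3,6-tribromo-4,5-bis(methoxymethoxy)phenyl]methoxy}methyl)benzaldehyde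
Conditions: Ir[dF(CF3)ppy]2(bpy)PF6 (2 mol %), NiCl2·dme (5 mol %), dtbbpy (5 mol %), K2HPO4 (2 equiv), dioxane/DMA 5:1, blue LEDs, rt, 24 h (7 in 1.3-fold excess)
Reagents that add atoms: none
Why: Ni/photoredox dual-catalytic sp3–sp2 cross-coupling (single-electron transmetalation of an alkoxymethyltrifluoroborate): the O–CH2 carbon, normally an oxocarbenium-type electrophile, is delivered as a carbanion equivalent (nucleophilic α-alkoxymethyl radical captured by Ni) to the electrophilic C–Br carbon, and Ni(0) should insert only into the unhindered, para-formyl-activated C–Br of 8 because every C–Br of 7 is flanked on both sides on an electron-rich ring.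

**Step 6**
Reactants: 9 2-hydroxy-4-({[2,3,6-tribromo-4,5-bis(methoxymethoxy)phenyl]methoxy}methyl)benzaldehyde
Product: 10 3,5-dibromo-2-hydroxy-4-({[2,3,6-tribromo-4,5-bis(methoxymethoxy)phenyl]methoxy}methyl)benzaldehyde
Conditions: NBS (2.2 equiv), NH4OAc (10 mol %), MeCN, 0 → 40 °C, dark
Reagents that add atoms: N-bromosuccinimide, O=C1CCC(=O)N1Br
Why: Phenol-directed electrophilic aromatic bromination: OH (ortho/para) and CHO (meta) both direct to C3 and C5, C6 is deactivated (as in salicylaldehyde → 3,5-dibromosalicylaldehyde), and the other ring is fully substituted, so over-bromination is impossible.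

**Step 7**
Reactants: 10 3,5-dibromo-2-hydroxy-4-({[2,3,6-tribromo-4,5-bis(methoxymethoxy)phenyl]methoxy}methyl)benzaldehyde
Product: 12 3,5-dibromo-4-({[2,3,6-tribromo-4,5-bis(methoxymethoxy)phenyl]methoxy}methyl)benzene-1,2-diol, via 3,5-dibromo-2-hydroxy-4-({[2,3,6-tribromo-4,5-bis(methoxymethoxy)phenyl]methoxy}methyl)phenyl formate 11 (not isolated)
Conditions: 30% H2O2 (1.3 equiv), NaOH (2.2 equiv), THF/H2O, 0 °C, Ar, 30 min; then 1 M HCl to pH 3
Reagents that add atoms: hydrogen peroxide, OO
Why: Dakin oxidation: hydroperoxide adds to the aldehyde of the ortho-phenoxide, the aryl group migrates to oxygen (Baeyer–Villiger-type), and the formate is hydrolysed in situ to the catechol; MOM acetals, the dibenzyl ether and aryl bromides tolerate cold dilute base.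

**Step 8**
Reactants: 12 3,5-dibromo-4-({[2,3,6-tribromo-4,5-bis(methoxymethoxy)phenyl]methoxy}methyl)benzene-1,2-diol
Product: 14 3,5-dibromo-4-{[(2,3,6-tribromo-4,5-dihydroxyphenyl)methoxy]methyl}benzene-1,2-diol, via pentakis(O-trimethylsilyl) ether 13 (not isolated)
Conditions: TMSOTf (8 equiv), 2,2′-bipyridyl (10 equiv), MeCN, 0 °C → rt; then H2O, rt; alcohol-free work-up
Reagents that add atoms: none
Why: Mild non-protic acetal cleavage (TMSOTf/2,2′-bipyridyl turns aryl MOM ethers into aryl TMS ethers and silylates the free phenols; water then hydrolyses all five silyl ethers), chosen because it avoids strong protic acid and nucleophilic solvent and so should leave the acid-labile p-hydroxybenzyl ether intact.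

**Compound list**
1 | 3,4-dihydroxybenzaldehyde | O=Cc1ccc(O)c(O)c1 | starting material
2 | 2,3,6-tribromo-4,5-dihydroxybenzaldehyde | O=Cc1c(Br)c(Br)c(O)c(O)c1Br | intermediate
3 | 2,3,6-tribromo-4,5-bis(methoxymethoxy)benzaldehyde | O=Cc1c(Br)c(Br)c(OCOC)c(OCOC)c1Br | intermediate
4 | [2,3,6-tribromo-4,5-bis(methoxymethoxy)phenyl]methanol | OCc1c(Br)c(Br)c(OCOC)c(OCOC)c1Br | intermediate
5 | potassium (bromomethyl)trifluoroborate | [K+].F[B-](F)(F)CBr | starting material
6 | potassium [2,3,6-tribromo-4,5-bis(methoxymethoxy)phenyl]methanolate | [K+].[O-]Cc1c(Br)c(Br)c(OCOC)c(OCOC)c1Br | intermediate (not isolated)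
7 | potassium trifluoro({[2,3,6-tribromo-4,5-bis(methoxymethoxy)phenyl]methoxy}methyl)borate | [K+].F[B-](F)(F)COCc1c(Br)c(Br)c(OCOC)c(OCOC)c1Br | intermediate
8 | 4-bromo-2-hydroxybenzaldehyde | O=Cc1ccc(Br)cc1O | starting material
9 | 2-hydroxy-4-({[2,3,6-tribromo-4,5-bis(methoxymethoxy)phenyl]methoxy}methyl)benzaldehyde | O=Cc1ccc(COCc2c(Br)c(Br)c(OCOC)c(OCOC)c2Br)cc1O | intermediate
10 | 3,5-dibromo-2-hydroxy-4-({[2,3,6-tribromo-4,5-bis(methoxymethoxy)phenyl]methoxy}methyl)benzaldehyde | O=Cc1cc(Br)c(COCc2c(Br)c(Br)c(OCOC)c(OCOC)c2Br)c(Br)c1O | intermediate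
11 | 3,5-dibromo-2-hydroxy-4-({[2,3,6-tribromo-4,5-bis(methoxymethoxy)phenyl]methoxy}methyl)phenyl formate | O=COc1cc(Br)c(COCc2c(Br)c(Br)c(OCOC)c(OCOC)c2Br)c(Br)c1O | intermediate (not isolated)
12 | 3,5-dibromo-4-({[2,3,6-tribromo-4,5-bis(methoxymethoxy)phenyl]methoxy}methyl)benzene-1,2-diol | Oc1cc(Br)c(COCc2c(Br)c(Br)c(OCOC)c(OCOC)c2Br)c(Br)c1O | intermediate
13 | pentakis(O-trimethylsilyl) ether of 14 | C[Si](C)(C)Oc1cc(Br)c(COCc2c(Br)c(Br)c(O[Si](C)(C)C)c(O[Si](C)(C)C)c2Br)c(Br)c1O[Si](C)(C)C | intermediate (not isolated)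
14 | 3,5-dibromo-4-{[(2,3,6-tribromo-4,5-dihydroxyphenyl)methoxy]methyl}benzene-1,2-diol | Oc1cc(Br)c(COCc2c(Br)c(O)c(O)c(Br)c2Br)c(Br)c1O | target

**Totals**
Total steps: 8. Longest linear sequence: 8 (1 → 14); compounds 5 and 8 are purchased.

**Three steps most likely to fail**

Step 5 (key coupling). The risks are Ni sequestration by the free salicylaldehyde, slow capture of a bulky radical, and stray insertion into the C–Br bonds of the tribromo ring. The fallback delivers the same alkoxymethyl carbanion equivalent by two-electron Sn→Pd transmetalation instead of the radical/Ni manifold. It sets out from 4: the potassium alkoxide (KH, THF, 0 °C → rt) is O-alkylated with tributyl(iodomethyl)stannane to give tributyl({[2,3,6-tribromo-4,5-bis(methoxymethoxy)phenyl]methoxy}methyl)stannane F1. F1 is then coupled with 8 under Stille conditions (Pd(PPh3)4, CuI, CsF, DMF, 60–80 °C). PPh3-ligated Pd should insert into the activated C–Br of 8 but not into doubly flanked, electron-rich C–Br bonds. The product is 9, where the route is rejoined.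

Step 1 (third bromination of a formyl-deactivated ring; possible bromodeformylation). The fallback postpones the last bromine until the formyl group is gone. It sets out from 1: Br2 (2.1 equiv), AcOH, rt stops cleanly at 2,3-dibromo-4,5-dihydroxybenzaldehyde F2. NaBH4 (THF/H2O, 0 °C) gives 2,3-dibromo-4,5-dihydroxybenzyl alcohol F3, whose last free position is ortho to OH and no longer deactivated. NBS (1.0 equiv), MeCN, −20 °C gives 2,3,6-tribromo-4,5-dihydroxybenzyl alcohol F4. Phenol-selective acetalisation (MOMCl 2.2 equiv, K2CO3, acetone, 0 °C) then gives 4, where the route is rejoined.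

Step 8 (acetal cleavage next to an ionisable p-hydroxybenzyl ether). The fallback replaces acid-labile MOM by fluoride-labile SEM so that the last step is non-acidic. It sets out from 2: SEMCl, i-Pr2NEt, CH2Cl2 gives 2,3,6-tribromo-4,5-bis{[2-(trimethylsilyl)ethoxy]methoxy}benzaldehyde F5. The conditions of steps 3–7 are then repeated unchanged, giving in turn:
- [2,3,6-tribromo-4,5-bis{[2-(trimethylsilyl)ethoxy]methoxy}phenyl]methanol F6;
- potassium trifluoro({[2,3,6-tribromo-4,5-bis{[2-(trimethylsilyl)ethoxy]methoxy}phenyl]methoxy}methyl)borate F7;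
- 2-hydroxy-4-({[2,3,6-tribromo-4,5-bis{[2-(trimethylsilyl)ethoxy]methoxy}phenyl]methoxy}methyl)benzaldehyde F8 (from F7 and 8);
- 3,5-dibromo-2-hydroxy-4-({[2,3,6-tribromo-4,5-bis{[2-(trimethylsilyl)ethoxy]methoxy}phenyl]methoxy}methyl)benzaldehyde F9;
- 3,5-dibromo-4-({[2,3,6-tribromo-4,5-bis{[2-(trimethylsilyl)ethoxy]methoxy}phenyl]methoxy}methyl)benzene-1,2-diol F10.

TBAF (THF, rt → 45 °C, Ar), then a pH 5 buffer, fragments both SEM groups from F10 and gives 14 directly.

**Further compounds**
F1 | step 5 | tributyl({[2,3,6-tribromo-4,5-bis(methoxymethoxy)phenyl]methoxy}methyl)stannane | CCCC[Sn](CCCC)(CCCC)COCc1c(Br)c(Br)c(OCOC)c(OCOC)c1Br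
F2 | step 1 | 2,3-dibromo-4,5-dihydroxybenzaldehyde | O=Cc1cc(O)c(O)c(Br)c1Br
F3 | step 1 | 2,3-dibromo-4,5-dihydroxybenzyl alcohol | OCc1cc(O)c(O)c(Br)c1Br
F4 | step 1 | 2,3,6-tribromo-4,5-dihydroxybenzyl alcohol | OCc1c(Br)c(Br)c(O)c(O)c1Br
F5 | step 8 | 2,3,6-tribromo-4,5-bis{[2-(trimethylsilyl)ethoxy]methoxy}benzaldehyde | O=Cc1c(Br)c(Br)c(OCOCC[Si](C)(C)C)c(OCOCC[Si](C)(C)C)c1Br
F6 | step 8 | [2,3,6-tribromo-4,5-bis{[2-(trimethylsilyl)ethoxy]methoxy}phenyl]methanol | OCc1c(Br)c(Br)c(OCOCC[Si](C)(C)C)c(OCOCC[Si](C)(C)C)c1Br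
F7 | step 8 | potassium trifluoro({[2,3,6-tribromo-4,5-bis{[2-(trimethylsilyl)ethoxy]methoxy}phenyl]methoxy}methyl)borate | [K+].F[B-](F)(F)COCc1c(Br)c(Br)c(OCOCC[Si](C)(C)C)c(OCOCC[Si](C)(C)C)c1Br
F8 | step 8 | 2-hydroxy-4-({[2,3,6-tribromo-4,5-bis{[2-(trimethylsilyl)ethoxy]methoxy}phenyl]methoxy}methyl)benzaldehyde | O=Cc1ccc(COCc2c(Br)c(Br)c(OCOCC[Si](C)(C)C)c(OCOCC[Si](C)(C)C)c2Br)cc1O
F9 | step 8 | 3,5-dibromo-2-hydroxy-4-({[2,3,6-tribromo-4,5-bis{[2-(trimethylsilyl)ethoxy]methoxy}phenyl]methoxy}methyl)benzaldehyde | O=Cc1cc(Br)c(COCc2c(Br)c(Br)c(OCOCC[Si](C)(C)C)c(OCOCC[Si](C)(C)C)c2Br)c(Br)c1O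
F10 | step 8 | 3,5-dibromo-4-({[2,3,6-tribromo-4,5-bis{[2-(trimethylsilyl)ethoxy]methoxy}phenyl]methoxy}methyl)benzene-1,2-diol | Oc1cc(Br)c(COCc2c(Br)c(Br)c(OCOCC[Si](C)(C)C)c(OCOCC[Si](C)(C)C)c2Br)c(Br)c1O
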